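Ring C is cut at O1–C8a and C4–C4a, so that ring A becomes the aryne C4a≡C8a (4-geranyl-3,5-dimethoxybenzyne, from a 2-silylaryl triflate) and C2–C4 with O1 an (S)-β-hydroxy N-methoxy-N-methylamide. In one operation the alkoxide adds to C8a and the resulting C4a carbanion closes onto the amide carbonyl, a formal [4+2] annulation that delivers the complete flavanone. The step exploits the ortho relationship of O1 and the C4 acyl group on ring A and the C5 oxygen, which polarises the aryne so that oxygen enters at C8a. C2 is set beforehand by asymmetric transfer hydrogenation; chelation-controlled cleavage of the C5 methyl ether ends the route.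

Key step: step 8

Remark: the target is read as the (2S)-flavanone with an (E)-geranyl group at C6 (flavanone numbering O1, C2, C3, C4, C4a, C5–C8, C8a); "geranyl" means (2E)-3,7-dimethylocta-2,6-dien-1-yl; compounds 1, 2 and 14 are taken as commercial.

Step 1
Reactants: 1 1,3-dimethoxybenzene; 2 geranyl bromide
Product: 4 2-geranyl-1,3-dimethoxybenzene, via 2,6-dimethoxyphenyllithium 3 (not isolated)
Conditions: n-BuLi, THF, 0 °C to rt; then CuI (10 mol %), 2, −78 °C to rt
Reagents that add atoms: none
Why: Directed ortho-metalation between the two methoxy groups, then copper-assisted SN2 alkylation of the aryllithium by the primary allylic bromide, should give the 2-geranyl arene with the (E)-alkene intact.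

Step 2
Reactants: 4 2-geranyl-1,3-dimethoxybenzene
Product: 6 4-geranyl-3,5-dimethoxyphenol, via aryl pinacol boronate 5 (not isolated)
Conditions: [Ir(OMe)(cod)]2 (1.5 mol %), 4,4'-di-tert-butyl-2,2'-bipyridine (3 mol %), B2pin2 (0.55 equiv), THF, 80 °C; then 30% aq. H2O2, NaOH, THF, 0 °C
Reagents that add atoms: hydrogen peroxide, OO (the boron of 5 comes from bis(pinacolato)diboron, CC1(C)OB(OC1(C)C)B1OC(C)(C)C(C)(C)O1, and is lost again)
Why: Sterically controlled iridium-catalysed C–H borylation should take the only ring C–H without an ortho substituent (para to geranyl) and boronate oxidation then gives the phenol, the trisubstituted chain alkenes being poor substrates for the iridium boryl catalyst and for alkaline peroxide.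

Step 3
Reactants: 6 4-geranyl-3,5-dimethoxyphenol
Product: 7 4-geranyl-3,5-dimethoxyphenyl N-isopropylcarbamate
Conditions: i-PrNCO, Et3N (cat.), CH2Cl2, rt
Reagents that add atoms: isopropyl isocyanate, CC(C)N=C=O
Why: Base-catalysed carbamoylation of the phenol installs an ortho-directing group that can later be removed under mild base.

Step 4
Reactants: 7 4-geranyl-3,5-dimethoxyphenyl N-isopropylcarbamate
Product: 11 4-geranyl-3,5-dimethoxy-2-(trimethylsilyl)phenyl N-isopropylcarbamate, via N-silyl carbamate 8 (not isolated), via ortho-lithiated carbamate 9 (not isolated), via N-silyl C-silyl carbamate 10 (not isolated)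
Conditions: TBSOTf, TMEDA, Et2O, 0 °C to rt; then n-BuLi, TMEDA, −78 °C; then TMSCl, −78 °C to rt; then sat. aq. NH4Cl/MeOH
Reagents that add atoms: chlorotrimethylsilane, C[Si](C)(C)Cl (tert-butyldimethylsilyl triflate, CC(C)(C)[Si](C)(C)OS(=O)(=O)C(F)(F)F, stays only in 8 to 10)
Why: Directed ortho-metalation of the in situ N-silylated carbamate at the position flanked by carbamate and methoxy (the two free ortho positions are equivalent) and silyl quench should give the ortho-silyl carbamate, complex-induced lithiation at −78 °C being expected to outrun deprotonation of the benzylic/allylic CH2.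

Step 5
Reactants: 11 4-geranyl-3,5-dimethoxy-2-(trimethylsilyl)phenyl N-isopropylcarbamate
Product: 13 4-geranyl-3,5-dimethoxy-2-(trimethylsilyl)phenyl trifluoromethanesulfonate, via 2-silylphenol 12 (not isolated)
Conditions: DBU, Et2NH, MeCN, 40 °C; then PhNTf2, rt
Reagents that add atoms: N-phenylbis(trifluoromethanesulfonimide), O=S(=O)(N(c1ccccc1)S(=O)(=O)C(F)(F)F)C(F)(F)F
Why: E1cB cleavage of the N–H carbamate (isocyanate trapped by diethylamine) frees the phenoxide, which is O-triflated in the same flask without any acid that could protodesilylate the electron-rich aryl silane.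

Step 6
Reactants: 14 ethyl 3-(3,4-dimethoxyphenyl)-3-oxopropanoate
Product: 15 ethyl (S)-3-(3,4-dimethoxyphenyl)-3-hydroxypropanoate
Conditions: RuCl(p-cymene)[(S,S)-TsDPEN] (1 mol %), HCO2H/Et3N (5:2), rt
Reagents that add atoms: none
Why: Noyori asymmetric transfer hydrogenation of the aryl ketone, in which the (S,S)-catalyst should deliver hydride through the same aryl/arene CH–π transition state as for acetophenone and so give the (S)-benzylic alcohol that becomes C2 of the target.

Step 7
Reactants: 15 ethyl (S)-3-(3,4-dimethoxyphenyl)-3-hydroxypropanoate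
Product: 16 (S)-3-(3,4-dimethoxyphenyl)-3-hydroxy-N-methoxy-N-methylpropanamide
Conditions: MeNHOMe·HCl, AlMe3, CH2Cl2, 0 °C to rt; then aq. potassium sodium tartrate
Reagents that add atoms: N,O-dimethylhydroxylamine hydrochloride, CNOC.Cl
Why: Aluminium-amide aminolysis of the ester (Weinreb amide formation), assisted by the free β-hydroxyl, should proceed without touching the stereocentre, and the non-acidic work-up spares the electron-rich benzylic alcohol.

Step 8
Reactants: 16 (S)-3-(3,4-dimethoxyphenyl)-3-hydroxy-N-methoxy-N-methylpropanamide; 13 4-geranyl-3,5-dimethoxy-2-(trimethylsilyl)phenyl trifluoromethanesulfonate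
Product: 21 (S)-2-(3,4-dimethoxyphenyl)-6-geranyl-5,7-dimethoxychroman-4-one, via sodium alkoxide 17 (not isolated), via aryne 18 (not isolated), via aryl anion 19 (not isolated), via hemiaminal alkoxide 20 (not isolated)
Conditions: 16 (1.3 equiv), NaH (1.3 equiv), THF, 0 °C; then 13, CsF, 18-crown-6, THF, 0 °C to rt; then AcOH, 0 °C
Reagents that add atoms: none
Why: Proposed new method: deprotonation by NaH leaves alkoxide 17 without any proton source and fluoride releases aryne 18 from 13; 17 should add at C8a, the aryne carbon remote from the C5 methoxy group (a 3-alkoxy group distorts the aryne so that nucleophiles enter meta to it and the carbanion forms ortho to oxygen), and the C4a anion 19 then attacks the tethered N-methoxy-N-methylamide carbonyl, so that the O1–C8a and C4–C4a bonds form in one operation. Ring C closes by a 6-exo-trig acyl addition (overall a formal [4+2] annulation of an O–C–C–C unit onto the aryne), giving hemiaminal alkoxide 20, which should collapse to ketone 21 only on the acidic quench. The closest known reaction type is the fluoride-triggered annulation of arynes with salicylate esters to xanthones (O-arylation, then intramolecular acyl capture), along with aryne insertion into the C–O bond of carboxylic acids and the N–C(O) bond of β-lactams; new here are an aliphatic β-alkoxide as the O-nucleophile and an amide as the acyl trap. No new stereocentre remains in 21 (C4 of 20 is lost on collapse), and C2 is carried unchanged from 16 because none of its bonds is broken. The step needs regioselective O-addition (secured by the C5 methoxy group), acyl capture faster than proton transfer to 19 (secured by the aprotic medium and the six-membered transition state) and no retro-aldol, β-elimination or retro-oxa-Michael erosion of C2 (addressed by low temperature and by keeping the ketone masked as 20 until the base is quenched).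

Step 9
Reactants: 21 (S)-2-(3,4-dimethoxyphenyl)-6-geranyl-5,7-dimethoxychroman-4-one
Product: 23 (S)-2-(3,4-dimethoxyphenyl)-6-geranyl-5-hydroxy-7-methoxychroman-4-one (CNP0310479.1), via aryloxymagnesium iodide 22 (not isolated)
Conditions: MgI2·OEt2, THF, 60 °C; then 0.5 M aq. HCl, 0 °C
Reagents that add atoms: none
Why: Chelation-controlled Lewis-acid demethylation, in which magnesium bound between the C4 carbonyl and the peri C5 methoxy oxygen activates only that methyl group for SN2 attack by iodide, so the other three methyl ethers, the geranyl chain and C2 should be left alone under these mild conditions.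

Compound list
1 | 1,3-dimethoxybenzene | COc1cccc(OC)c1 | starting material
2 | geranyl bromide, (2E)-1-bromo-3,7-dimethylocta-2,6-diene | BrC/C=C(\C)CCC=C(C)C | starting material
3 | 2,6-dimethoxyphenyllithium | [Li]c1c(OC)cccc1OC | intermediate (not isolated)
4 | 2-geranyl-1,3-dimethoxybenzene | COc1cccc(OC)c1C/C=C(\C)CCC=C(C)C | intermediate
5 | 2-(4-geranyl-3,5-dimethoxyphenyl)-4,4,5,5-tetramethyl-1,3,2-dioxaborolane | COc1cc(B2OC(C)(C)C(C)(C)O2)cc(OC)c1C/C=C(\C)CCC=C(C)C | intermediate (not isolated)
6 | 4-geranyl-3,5-dimethoxyphenol | COc1cc(O)cc(OC)c1C/C=C(\C)CCC=C(C)C | intermediate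
7 | 4-geranyl-3,5-dimethoxyphenyl N-isopropylcarbamate | COc1cc(OC(=O)NC(C)C)cc(OC)c1C/C=C(\C)CCC=C(C)C | intermediate
8 | 4-geranyl-3,5-dimethoxyphenyl N-(tert-butyldimethylsilyl)-N-isopropylcarbamate | COc1cc(OC(=O)N(C(C)C)[Si](C)(C)C(C)(C)C)cc(OC)c1C/C=C(\C)CCC=C(C)C | intermediate (not isolated)
9 | 2-lithio derivative of 8 | COc1cc(OC(=O)N(C(C)C)[Si](C)(C)C(C)(C)C)c([Li])c(OC)c1C/C=C(\C)CCC=C(C)C | intermediate (not isolated)
10 | 4-geranyl-3,5-dimethoxy-2-(trimethylsilyl)phenyl N-(tert-butyldimethylsilyl)-N-isopropylcarbamate | COc1cc(OC(=O)N(C(C)C)[Si](C)(C)C(C)(C)C)c([Si](C)(C)C)c(OC)c1C/C=C(\C)CCC=C(C)C | intermediate (not isolated)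
11 | 4-geranyl-3,5-dimethoxy-2-(trimethylsilyl)phenyl N-isopropylcarbamate | COc1cc(OC(=O)NC(C)C)c([Si](C)(C)C)c(OC)c1C/C=C(\C)CCC=C(C)C | intermediate
12 | 4-geranyl-3,5-dimethoxy-2-(trimethylsilyl)phenol | COc1cc(O)c([Si](C)(C)C)c(OC)c1C/C=C(\C)CCC=C(C)C | intermediate (not isolated)
13 | 4-geranyl-3,5-dimethoxy-2-(trimethylsilyl)phenyl trifluoromethanesulfonate | COc1cc(OS(=O)(=O)C(F)(F)F)c([Si](C)(C)C)c(OC)c1C/C=C(\C)CCC=C(C)C | intermediate
14 | ethyl 3-(3,4-dimethoxyphenyl)-3-oxopropanoate | CCOC(=O)CC(=O)c1ccc(OC)c(OC)c1 | starting material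
15 | ethyl (S)-3-(3,4-dimethoxyphenyl)-3-hydroxypropanoate | CCOC(=O)C[C@H](O)c1ccc(OC)c(OC)c1 | intermediate
16 | (S)-3-(3,4-dimethoxyphenyl)-3-hydroxy-N-methoxy-N-methylpropanamide | CON(C)C(=O)C[C@H](O)c1ccc(OC)c(OC)c1 | intermediate
17 | sodium alkoxide of 16 | CON(C)C(=O)C[C@H]([O-])c1ccc(OC)c(OC)c1.[Na+] | intermediate (not isolated)
18 | 4-geranyl-3,5-dimethoxybenzyne | COC1=C(C/C=C(\C)CCC=C(C)C)C(OC)=CC#C1 | intermediate (not isolated)
19 | (S)-aryl ether with a carbanion at C4a, sodium salt | CON(C)C(=O)C[C@H](Oc1cc(OC)c(C/C=C(\C)CCC=C(C)C)c(OC)[c-]1)c1ccc(OC)c(OC)c1.[Na+] | intermediate (not isolated)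
20 | (2S)-2-(3,4-dimethoxyphenyl)-6-geranyl-5,7-dimethoxy-4-[methoxy(methyl)amino]chroman-4-olate, sodium salt (C4 epimers) | COc1ccc([C@@H]2CC([O-])(N(C)OC)c3c(OC)c(C/C=C(\C)CCC=C(C)C)c(OC)cc3O2)cc1OC.[Na+] | intermediate (not isolated)
21 | (S)-2-(3,4-dimethoxyphenyl)-6-geranyl-5,7-dimethoxychroman-4-one | COc1ccc([C@@H]2CC(=O)c3c(OC)c(C/C=C(\C)CCC=C(C)C)c(OC)cc3O2)cc1OC | intermediate
22 | iodomagnesium 5-phenolate of the target | COc1ccc([C@@H]2CC(=O)c3c(O[Mg]I)c(C/C=C(\C)CCC=C(C)C)c(OC)cc3O2)cc1OC | intermediate (not isolated)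
23 | (S)-2-(3,4-dimethoxyphenyl)-6-geranyl-5-hydroxy-7-methoxychroman-4-one (CNP0310479.1) | COc1ccc([C@@H]2CC(=O)c3c(cc(OC)c(C/C=C(\C)CCC=C(C)C)c3O)O2)cc1OC | target

Total step count: 9

Longest linear sequence: 7 steps (steps 1, 2, 3, 4, 5, 8, 9); steps 6 and 7 form the second branch.

Steps most likely to fail

1. Step 8 (key step). The capture of aryne 18 by alkoxide 17 may be overtaken by protonation of aryl anion 19 to an open-chain aryl ether, by retro-aldol or β-elimination of 17, or by attack of 17 on silicon or sulfur of 13. The fallback uses known reactions, sets out from aryne precursor 13 and comes back at flavanone 21. CsF-triggered insertion of aryne 18 into acetic acid (CC(=O)O; THF, sealed tube, 125 °C; O-arylation then acyl shift, with oxygen again entering at C8a) should give 1-(3-geranyl-6-hydroxy-2,4-dimethoxyphenyl)ethan-1-one F1. Condensation with N,N-dimethylformamide dimethyl acetal (COC(OC)N(C)C, 90 °C) should give (E)-3-(dimethylamino)-1-(3-geranyl-6-hydroxy-2,4-dimethoxyphenyl)prop-2-en-1-one F2, which should cyclise in warm acetic acid to 6-geranyl-5,7-dimethoxy-4H-chromen-4-one F3. Rhodium-catalysed asymmetric conjugate addition (Hayashi–Miyaura type) of 3,4-dimethoxyphenylboronic acid (OB(O)c1ccc(OC)c(OC)c1) to F3 should then give 21. It is run with [Rh(OH)(cod)]2 in toluene/H2O and the antipode of an atropisomeric diphosphine (BINAP or MeO-BIPHEP family) that sends the aryl group to the face giving (2S).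

2. Step 2. Iridium boryl or hydride species may hydroborate or isomerise the chain alkenes, or borylation may stray ortho to a methoxy group. The fallback sets out from geranyl bromide 2 and commercial 3,5-dimethoxyphenol (COc1cc(O)cc(OC)c1) and comes back at phenol 6, replacing steps 1 and 2. Silylation (i-Pr3SiCl, imidazole, DMF) gives (3,5-dimethoxyphenoxy)triisopropylsilane F4. n-BuLi in THF at 0 °C should deprotonate between the two methoxy groups, the bulky silyl ether blocking the other positions, to give 2,6-dimethoxy-4-(triisopropylsilyloxy)phenyllithium F5. CuI-assisted alkylation with 2 gives (4-geranyl-3,5-dimethoxyphenoxy)triisopropylsilane F6, and Bu4NF in THF releases 6.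

3. Step 9. The C2 configuration may erode through Lewis-acid-assisted opening of ring C to the chalcone, or cleavage may be slow because the C5 methoxy group is flanked by the geranyl group. The fallback moves the demethylation ahead of the stereocentre; it sets out from aryne precursor 13 and comes back at target 23. Chromone F3 is made from 13 as in the fallback for step 8 (via F1 and F2). MgI2·OEt2 in THF at 60 °C should then give 6-geranyl-5-hydroxy-7-methoxy-4H-chromen-4-one F7 while no stereocentre is present. The rhodium-catalysed asymmetric conjugate addition of 3,4-dimethoxyphenylboronic acid, run on F7 under neutral conditions ([Rh(OH)(cod)]2, the same diphosphine antipode, toluene/H2O), should give 23 directly.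

Further compounds
F1 | step 8 | 1-(3-geranyl-6-hydroxy-2,4-dimethoxyphenyl)ethan-1-one | CC(=O)c1c(O)cc(OC)c(C/C=C(\C)CCC=C(C)C)c1OC
F2 | step 8 | (E)-3-(dimethylamino)-1-(3-geranyl-6-hydroxy-2,4-dimethoxyphenyl)prop-2-en-1-one | CN(C)/C=C/C(=O)c1c(O)cc(OC)c(C/C=C(\C)CCC=C(C)C)c1OC
F3 | step 8 | 6-geranyl-5,7-dimethoxy-4H-chromen-4-one | O=c1ccoc2cc(OC)c(C/C=C(\C)CCC=C(C)C)c(OC)c12
F4 | step 2 | (3,5-dimethoxyphenoxy)triisopropylsilane | COc1cc(O[Si](C(C)C)(C(C)C)C(C)C)cc(OC)c1
F5 | step 2 | 2,6-dimethoxy-4-(triisopropylsilyloxy)phenyllithium | COc1cc(O[Si](C(C)C)(C(C)C)C(C)C)cc(OC)c1[Li]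
F6 | step 2 | (4-geranyl-3,5-dimethoxyphenoxy)triisopropylsilane | COc1cc(O[Si](C(C)C)(C(C)C)C(C)C)cc(OC)c1C/C=C(\C)CCC=C(C)C
F7 | step 9 | 6-geranyl-5-hydroxy-7-methoxy-4H-chromen-4-one | O=c1ccoc2cc(OC)c(C/C=C(\C)CCC=C(C)C)c(O)c12
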